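2 numbers are asked of this flask: the part of the substrate gone and the target left standing.

substrate 0.069 M; gas 38 mM (held); free catalyst 9.0 mM; time 6.0 min
    reagent + free catalyst ⇌ catalyst intermediate A (K1 = 5.58 L mol⁻¹, k1 = 279 L mol⁻¹ s⁻¹)
    substrate + catalyst intermediate A ⇌ catalyst intermediate B (K2 = 36.6 L mol⁻¹, k2 = 24.0 L mol⁻¹ s⁻¹)
    catalyst intermediate B → free catalyst + target (k3 = 0.905 s⁻¹)
    free catalyst + target → spent catalyst (k4 = 0.945 L mol⁻¹ s⁻¹)
    gas ⇌ reagent, rate k5*(csat - [reagent]) (k5 = 0.203 s⁻¹, csat = 38 mM)
- part of the substrate gone at 6.0 min
- the target standing at 6.0 min, as a percentage of the substrate charged
- at the start none of reagent is dissolved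
- run time (flask): 6.0 min

The bench rule divides substrate by catalyst and turnover rate. At 0.905 s⁻¹ the charge would pass in 8.47 s, far shorter than the run, so the rule promises a finished flask. Its border lies in step 4: by that step alone, with free catalyst as charged, target has a half-life of 1.4 min, shorter than the run, so the catalyst's own lifetime has to be counted.

Take reagent at saturation. Catalyst intermediate A falls back at 50.0 s⁻¹, faster than step 2 draws it off at 1.66 s⁻¹ with substrate as charged, so it stands at 0.212 of the free catalyst. Catalyst intermediate B goes forward with a share of 58.0%. Together these give the survival factor 3.12, a selectivity factor: how many turnovers a free catalyst makes per death when substrate and target stand equal.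

With X the fraction of substrate gone and target taken equal to X, the odds of turnover against death are S times the fraction of substrate left, divided by X. Summing the deaths gives a cost, the natural logarithm of the inverse of the fraction left, less X, which the budget, S times catalyst charge over substrate charge, must pay. That budget is 0.407. A fraction gone of 0.5 costs 0.193 and one of 0.7 costs 0.504, so this reckoning places the stall between them. Target lies 13.0% of the charge below conversion, since each death takes one target.

The forecast gives 66% and 53%, from “the free catalyst being killed by the target”.

The flask gives 67.0% and 53.9%. At 6.00 min spent catalyst in this flask holds >99.9% of the catalyst charged. The conversion reached costs 0.438, slightly more than the budget of 0.407.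

In the neighbour flask with 0.28 M of substrate, S gives a budget of 0.100. That lies between the cost 0.0567 at a fraction gone of 0.300 and 0.193 at 0.5, with target 3.21% of the charge below conversion. That neighbour flask gives 35.5% and 32.3%.

(All constants are those of an exercise; the result is computed.)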